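**Retrosynthetic overview**
1. The prenyl group goes on last: ring B of the des-prenyl isoflavone 12 is symmetric (3′ ≡ 5′), so Friedel–Crafts C-prenylation can give only one ring-B regioisomer.
2. Ring C (the pyranone) is the only ring that is built; it is closed from 2-hydroxydeoxybenzoin 9 with a one-carbon amide acetal, and the two MOM groups come off in the same pot.
3. Key disconnection, ArC(=O)CH2–Ar′: the α-carbon of the ring-A acetophenone is made electrophilic (trivalent-iodine enolonium) and is joined to the ring-B carbon between the two oxygens, delivered as an arylzinc – two carbons that are both natively nucleophilic.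
4. The ring-B nucleophile is fixed regiochemically by directed ortho-metalation of bis-MOM 5-methoxyresorcinol; ring A comes from 2,4-dihydroxyacetophenone. Rings A and B are bought as arenes.

Assumption: the target has no stereocentre and no stereogenic double bond (the alkene carries two identical methyl groups), so it is achiral and no stereocontrol is needed.

**Route**

Step 1
Reactants: 1 5-methoxybenzene-1,3-diol (5-methoxyresorcinol)
Product: 2 1-methoxy-3,5-bis(methoxymethoxy)benzene
Conditions: NaH (2.4 equiv), MOMCl (2.4 equiv), DMF, 0 °C to rt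
Reagents that add atoms: chloromethyl methyl ether (MOMCl), COCCl
Why: Williamson-type O-alkylation of both phenoxides gives the bis-MOM ether, whose two acetal oxygens later direct lithiation to the carbon between them and keep the future 2′/6′-hydroxyls from cyclising onto the ketone.

Step 2
Reactants: 3 1-(2,4-dihydroxyphenyl)ethan-1-one (2,4-dihydroxyacetophenone)
Product: 4 trimethyl({1-[2,4-bis(trimethylsilyloxy)phenyl]ethenyl}oxy)silane
Conditions: TMSOTf (3.3 equiv), Et3N (4.5 equiv), CH2Cl2, 0 °C to rt; pentane extraction, filtration, used crude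
Reagents that add atoms: trimethylsilyl trifluoromethanesulfonate, C[Si](C)(C)OS(=O)(=O)C(F)(F)F
Why: Soft enolisation/O-silylation (silyl triflate with tertiary amine) caps both phenols and converts the methyl ketone into its TMS enol ether in one operation, giving the enol nucleophile that the next step inverts in polarity.

Step 3
Reactants: 2 1-methoxy-3,5-bis(methoxymethoxy)benzene; 4 trimethyl({1-[2,4-bis(trimethylsilyloxy)phenyl]ethenyl}oxy)silane
Product: 9 1-(2,4-dihydroxyphenyl)-2-[4-methoxy-2,6-bis(methoxymethoxy)phenyl]ethan-1-one, via aryllithium 5 (not isolated), via diarylzinc 6 (not isolated), via enolonium tosylate 7 (not isolated), via bis-silyl ketone 8 (not isolated)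
Conditions: (a) 2 (2.4 equiv), n-BuLi, Et2O, 0 °C to rt, then ZnCl2 (0.5 equiv per Li), Et2O, 0 °C; (b) 4 (1.0 equiv), PhI(OH)OTs (1.05 equiv), BF3·OEt2 (1.5 equiv), CH2Cl2, −78 °C, 5 min; (c) solution (a) into (b), −78 to −20 °C, aq NH4Cl; (d) K2CO3 (cat.), MeOH, 0 °C
Reagents that add atoms: none
Why: Proposed new method: arylation of a preformed ketone enolonium by a diarylzinc – PhI(OH)OTs/BF3·OEt2 converts the TMS enol ether at −78 °C into an O-bound λ3-iodanyl enol ether whose CH2 carbon is a strong electrophile (SN2′-type attack with reductive loss of PhI), and the aryl–zinc σ-bond, placed between the two OMOM groups by directed ortho-metalation, is a far better and strictly ipso-selective carbon nucleophile than the parent arene, so the bond forms only at the required ring-B carbon, while the primary enolonium carbon tolerates the 2,6-disubstituted aryl and the silylated ortho oxygen cannot close to a benzofuranone (5-endo geometry); the closest known reaction types are the α-alkylation of such enolonium species with dialkylzincs and their α-arylation with indoles and pyrroles, and no stereocentre is formed.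

Step 4
Reactants: 9 1-(2,4-dihydroxyphenyl)-2-[4-methoxy-2,6-bis(methoxymethoxy)phenyl]ethan-1-one
Product: 12 3-(2,6-dihydroxy-4-methoxyphenyl)-7-hydroxy-4H-chromen-4-one, via enaminone 10 (not isolated), via bis-MOM isoflavone 11 (not isolated)
Conditions: DMF-DMA (1.5 equiv), THF, 60 °C; then 3 M HCl in MeOH, 50 °C
Reagents that add atoms: N,N-dimethylformamide dimethyl acetal, COC(OC)N(C)C
Why: Amide-acetal (enaminone) isoflavone synthesis – DMF-DMA condenses at the doubly activated CH2, the 2-hydroxyl adds to the enaminone and dimethylamine is lost on acidification to close ring C, and the same methanolic HCl cleaves both aryl MOM acetals only once the chromone exists, after which a 2′-hydroxyl can no longer cyclise onto C-4.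

Step 5
Reactants: 12 3-(2,6-dihydroxy-4-methoxyphenyl)-7-hydroxy-4H-chromen-4-one; 13 2-methylbut-3-en-2-ol
Product: 14 3-[2,6-dihydroxy-4-methoxy-3-(3-methylbut-2-en-1-yl)phenyl]-7-hydroxy-4H-chromen-4-one
Conditions: 13 (1.5 equiv), BF3·OEt2 (0.5 equiv), 1,4-dioxane, rt, stopped at partial conversion, 12 recycled
Reagents that add atoms: none
Why: Friedel–Crafts C-prenylation – BF3 ionises 13 to the 3,3-dimethylallyl cation, which attacks the phloroglucinol-type ring B much faster than the carbonyl-deactivated ring A, and because the two open ring-B positions of 12 are equivalent only one mono-prenyl regioisomer can form, with water as the only co-product and no stereocentre created.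

**Compound list**
1 | 5-methoxybenzene-1,3-diol (5-methoxyresorcinol) | COc1cc(O)cc(O)c1 | starting material
2 | 1-methoxy-3,5-bis(methoxymethoxy)benzene | COCOc1cc(OC)cc(OCOC)c1 | intermediate
3 | 1-(2,4-dihydroxyphenyl)ethan-1-one | CC(=O)c1ccc(O)cc1O | starting material
4 | trimethyl({1-[2,4-bis(trimethylsilyloxy)phenyl]ethenyl}oxy)silane | C=C(O[Si](C)(C)C)c1ccc(O[Si](C)(C)C)cc1O[Si](C)(C)C | intermediate
5 | [4-methoxy-2,6-bis(methoxymethoxy)phenyl]lithium | [Li]c1c(OCOC)cc(OC)cc1OCOC | intermediate
6 | bis[4-methoxy-2,6-bis(methoxymethoxy)phenyl]zinc | COCOc1cc(OC)cc(OCOC)c1[Zn]c1c(OCOC)cc(OC)cc1OCOC | intermediate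
7 | ({1-[2,4-bis(trimethylsilyloxy)phenyl]ethenyl}oxy)(phenyl)-λ3-iodanyl 4-methylbenzenesulfonate (O-bound enolonium, BF3-activated) | C=C(OI(OS(=O)(=O)c1ccc(C)cc1)c1ccccc1)c1ccc(O[Si](C)(C)C)cc1O[Si](C)(C)C | intermediate
8 | 1-[2,4-bis(trimethylsilyloxy)phenyl]-2-[4-methoxy-2,6-bis(methoxymethoxy)phenyl]ethan-1-one | COCOc1cc(OC)cc(OCOC)c1CC(=O)c1ccc(O[Si](C)(C)C)cc1O[Si](C)(C)C | intermediate
9 | 1-(2,4-dihydroxyphenyl)-2-[4-methoxy-2,6-bis(methoxymethoxy)phenyl]ethan-1-one | COCOc1cc(OC)cc(OCOC)c1CC(=O)c1ccc(O)cc1O | intermediate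
10 | 1-(2,4-dihydroxyphenyl)-3-(dimethylamino)-2-[4-methoxy-2,6-bis(methoxymethoxy)phenyl]prop-2-en-1-one (alkene geometry not defined, both isomers converge) | CN(C)C=C(C(=O)c1ccc(O)cc1O)c1c(OCOC)cc(OC)cc1OCOC | intermediate
11 | 7-hydroxy-3-[4-methoxy-2,6-bis(methoxymethoxy)phenyl]-4H-chromen-4-one | COCOc1cc(OC)cc(OCOC)c1-c1coc2cc(O)ccc2c1=O | intermediate
12 | 3-(2,6-dihydroxy-4-methoxyphenyl)-7-hydroxy-4H-chromen-4-one | COc1cc(O)c(-c2coc3cc(O)ccc3c2=O)c(O)c1 | intermediate
13 | 2-methylbut-3-en-2-ol | C=CC(C)(C)O | starting material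
14 | 3-[2,6-dihydroxy-4-methoxy-3-(3-methylbut-2-en-1-yl)phenyl]-7-hydroxy-4H-chromen-4-one | COc1cc(O)c(-c2coc3cc(O)ccc3c2=O)c(O)c1CC=C(C)C | target

**Step count**
Total steps: 5. Longest linear sequence: 4 (3 → 4 → 9 → 12 → 14, or equally 1 → 2 → 9 → 12 → 14).

**Steps most likely to fail, with fallbacks**

Step 3 is the largest risk. The diarylzinc may attack iodine instead of carbon, which would give a diaryliodonium salt or an α-tosyloxy or α-phenyl ketone, and the acid released may protonate the zinc reagent. The fallback keeps the same bond and the same polarity but replaces the transient trivalent-iodine enolonium by a stable α-bromoketone in a nickel-catalysed cross-coupling. It sets out from 3 and uses zinc reagent 6 made from 2 as before. TBSOTf/Et3N in CH2Cl2 gives tert-butyl({1-[2,4-bis(tert-butyldimethylsilyloxy)phenyl]ethenyl}oxy)dimethylsilane F1. NBS in THF at −78 °C converts it into 2-bromo-1-[2,4-bis(tert-butyldimethylsilyloxy)phenyl]ethan-1-one F2. Negishi coupling of this bromide with 6 (NiCl2(dme), 4,4′-di-tert-butyl-2,2′-bipyridine, THF/DMA, 0 °C) gives 1-[2,4-bis(tert-butyldimethylsilyloxy)phenyl]-2-[4-methoxy-2,6-bis(methoxymethoxy)phenyl]ethan-1-one F3. TBAF/AcOH in THF at 0 °C removes the two aryl silyl ethers, and the sequence comes back to the route at 9.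

Step 5 is the second risk. Over-prenylation at 5′, some ring-A attack and acid-induced chroman formation from the new ortho-prenyl phenol can keep the yield of 14 modest, realistically 30–45% per pass. The fallback replaces the cationic alkylation by halogenation and cross-coupling. It sets out from 12. NIS (1.0 equiv) in DMF at −20 °C iodinates the most electron-rich ring once to give 3-(2,6-dihydroxy-3-iodo-4-methoxyphenyl)-7-hydroxy-4H-chromen-4-one F5. Stille coupling with tributyl(3-methylbut-2-en-1-yl)stannane (Pd(PPh3)4 as the zerovalent palladium catalyst, LiCl, DMF, 80 °C) transfers the linear prenyl group and arrives at 14.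

Step 4 is the third risk. DMF-DMA can O-methylate the free 4-hydroxyl of ring A, and the enaminone may resist closure. The fallback switches from the amide acetal to a base-mediated Claisen formylation through an isolable hemiacetal. It sets out from 9. Ethyl formate and NaH (4 equiv) in THF at 0 °C to rt give 2,7-dihydroxy-3-[4-methoxy-2,6-bis(methoxymethoxy)phenyl]chroman-4-one F4 as a mixture of racemic diastereomers, whose two stereocentres vanish in the next operation. 3 M HCl in MeOH at 50 °C then dehydrates the hemiacetal and cleaves both MOM groups, coming back to the route at 12.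

**Further compounds**
F1 | step 3 | tert-butyl({1-[2,4-bis(tert-butyldimethylsilyloxy)phenyl]ethenyl}oxy)dimethylsilane | C=C(O[Si](C)(C)C(C)(C)C)c1ccc(O[Si](C)(C)C(C)(C)C)cc1O[Si](C)(C)C(C)(C)C
F2 | step 3 | 2-bromo-1-[2,4-bis(tert-butyldimethylsilyloxy)phenyl]ethan-1-one | BrCC(=O)c1ccc(O[Si](C)(C)C(C)(C)C)cc1O[Si](C)(C)C(C)(C)C
F3 | step 3 | 1-[2,4-bis(tert-butyldimethylsilyloxy)phenyl]-2-[4-methoxy-2,6-bis(methoxymethoxy)phenyl]ethan-1-one | COCOc1cc(OC)cc(OCOC)c1CC(=O)c1ccc(O[Si](C)(C)C(C)(C)C)cc1O[Si](C)(C)C(C)(C)C
F4 | step 4 | 2,7-dihydroxy-3-[4-methoxy-2,6-bis(methoxymethoxy)phenyl]chroman-4-one (mixture of racemic diastereomers) | COCOc1cc(OC)cc(OCOC)c1C1C(O)Oc2cc(O)ccc2C1=O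
F5 | step 5 | 3-(2,6-dihydroxy-3-iodo-4-methoxyphenyl)-7-hydroxy-4H-chromen-4-one | COc1cc(O)c(-c2coc3cc(O)ccc3c2=O)c(O)c1I
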